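Ring locants: C1 (CH–O), C2 (CMe2), C3=C4, C5 (=CH2), C6, C7, C8=C9 (Me on C9), C10, C11. Retrosynthetic cuts, in order: vanillate acyl–O; the C3=C4 π bond (a CO2H is put back on C3); the C3–C4 σ bond (retro-Ireland–Claisen); lactone acyl–O; C1–C2; C6–C7.
Enabling feature: the 1,1-disubstituted alkene on ring carbon C5 and the adjoining C4–C3 pair, CH2=C5–C4–C3, form a γ,δ-unsaturated acid once C3 bears CO2H. The retro-[3,3] shift exchanges the roles of C4 and the =CH2 carbon and inserts C(=O)–O, which gives a 13-membered lactone containing O–CH2–C5(=C4H2). C2 is quaternary, so loss of CO2 and H from C3 can only give C3=C4.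
Forward: open chain (C6–C7 by dianion alkylation, C1–C2 by reverse prenylation) → 13-membered lactone, the first ring → [3,3] contraction to the 11-membered carbocycle → decarboxylative olefination to the C3=C4/C5=CH2 diene → aroylation of O–C1.
Stereochemistry: (R)-C1 comes from reagent-controlled allylboration with the (+)-α-pinene-derived prenylborane. E-C8=C9 is carried in from geranyl bromide. E-C3=C4 comes from the elimination, in which both C3 epimers of the contraction product converge.
Key step: step 11

Remark on the chemistry: the SMILES is read as the (1R,3E,8E)-2,2,9-trimethyl-5-methylidenecycloundeca-3,8-dien-1-yl ester of vanillic acid.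
Remark on bookkeeping: a reagent whose atoms occur only in a non-isolated intermediate of a step is also entered under "Reagents that add atoms", with a note. TBS = tert-butyldimethylsilyl, Ipc = isopinocampheyl, MNBA = 2-methyl-6-nitrobenzoic anhydride. (−)-Ipc2BH is the stock reagent made from (+)-α-pinene and BH3·SMe2.

Step 1
Reactants: 1 2-methylprop-2-en-1-ol (methallyl alcohol); 2 geranyl bromide [(2E)-1-bromo-3,7-dimethylocta-2,6-diene]
Product: 4 (5E)-6,10-dimethyl-2-methylideneundeca-5,9-dien-1-ol, via dilithiated methallyl alcohol 3 (not isolated)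
Conditions: 1, n-BuLi (2.2 equiv), TMEDA, Et2O, 0 °C to rt; then 2, THF, −78 to 0 °C; H2O
Reagents that add atoms: n-BuLi, [Li]CCCC (lithium only in 3)
Why: Alkoxide-directed allylic lithiation gives the O,C-dianion, whose carbon terminus displaces the primary allylic bromide (SN2 dianion alkylation), so that C6–C7 is formed, the HOCH2–C(=CH2)–CH2 unit is installed and the E-trisubstituted alkene of 2 is carried over unchanged.

Step 2
Reactants: 4 (5E)-6,10-dimethyl-2-methylideneundeca-5,9-dien-1-ol
Product: 5 TBS ether of 4
Conditions: TBSCl, imidazole, CH2Cl2, rt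
Reagents that add atoms: TBSCl, CC(C)(C)[Si](C)(C)Cl
Why: Standard silyl ether protection of a primary alcohol masks the allylic OH through steps 3–8 and lowers the nucleophilicity of the neighbouring 1,1-disubstituted alkene.

Step 3
Reactants: 5 TBS ether of 4
Product: 7 racemic terminal epoxide, tert-butyl{[(5E)-8-(3,3-dimethyloxiran-2-yl)-6-methyl-2-methylideneoct-5-en-1-yl]oxy}dimethylsilane, via terminal bromohydrin 6 (not isolated)
Conditions: NBS (1.05 equiv), THF–H2O, 0 °C; crude 6, K2CO3, MeOH, rt
Reagents that add atoms: water, O; NBS, O=C1CCC(=O)N1Br (bromine only in 6)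
Why: Terminal-selective bromohydrin formation of an oligoprenyl chain in aqueous medium (bromonium opening by water at the tertiary carbon, the exposed isopropylidene end reacting first) followed by intramolecular Williamson closure should give the epoxide, whose stereocentre is erased in step 4.

Step 4
Reactants: 7 racemic terminal epoxide
Product: 8 (4E)-8-[(TBSO)methyl]-4-methylnona-4,8-dienal
Conditions: H5IO6 (1.2 equiv), THF–Et2O, 0 °C
Reagents that add atoms: none
Why: Periodic acid opens the trisubstituted epoxide at its tertiary carbon and cleaves the resulting glycol (Malaprade-type cleavage) to the C1 aldehyde and acetone without touching the remaining alkenes or, at 0 °C and short contact, the silyl ether.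

Step 5
Reactants: 8 (4E)-8-[(TBSO)methyl]-4-methylnona-4,8-dienal; 9 3-methylbuta-1,2-diene
Product: 12 (4R,7E)-11-[(TBSO)methyl]-3,3,7-trimethyldodeca-1,7,11-trien-4-ol, via B-prenyldiisopinocampheylborane 10 (not isolated), via diisopinocampheylborinate adduct 11 (not isolated)
Conditions: (−)-Ipc2BH, 9, THF, −25 °C; then 8, Et2O, −78 °C; NaOH, H2O2, 0 °C to rt
Reagents that add atoms: (−)-Ipc2BH, B([C@@H]1C[C@@H]2C[C@H]([C@H]1C)C2(C)C)[C@@H]1C[C@@H]2C[C@H]([C@H]1C)C2(C)C (boron and Ipc groups only in 10 and 11)
Why: Brown-type asymmetric allylboration (reverse prenylation): hydroboration of the allene gives prenylborane 10, which adds through a closed chair six-membered transition state with allyl inversion, so that C1–C2 and the quaternary carbon form together and the (+)-α-pinene-derived Ipc groups direct attack to the Si face of the aldehyde, setting (R)-C1.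

Step 6
Reactants: 12 (4R,7E)-11-[(TBSO)methyl]-3,3,7-trimethyldodeca-1,7,11-trien-4-ol
Product: 13 bis-TBS ether of 12
Conditions: TBSOTf, 2,6-lutidine, CH2Cl2, 0 °C to rt
Reagents that add atoms: TBSOTf, CC(C)(C)[Si](C)(C)OS(=O)(=O)C(F)(F)F
Why: Silylation with the triflate overcomes the neopentyl hindrance of the secondary alcohol and blocks γ-lactone formation once the acid is unveiled, with no change at C1.

Step 7
Reactants: 13 bis-TBS ether of 12
Product: 15 (4R,7E)-4-(TBSO)-11-[(TBSO)methyl]-3,3,7-trimethyldodeca-7,11-dien-1-ol, via B-alkylcatecholborane 14 (not isolated)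
Conditions: catecholborane (1.1 equiv), RhCl(PPh3)3 (cat.), THF, 0 °C to rt; NaOH, H2O2, 0 °C
Reagents that add atoms: hydrogen peroxide, OO; catecholborane, [H]B1Oc2ccccc2O1 (boron and catechol only in 14)
Why: Rhodium-catalysed hydroboration favours monosubstituted over 1,1-di- and trisubstituted alkenes far more strongly than uncatalysed hydroboration does, and the adjacent quaternary carbon enforces terminal (anti-Markovnikov) boron placement, so oxidation should give the primary alcohol only at the vinyl group.

Step 8
Reactants: 15 (4R,7E)-4-(TBSO)-11-[(TBSO)methyl]-3,3,7-trimethyldodeca-7,11-dien-1-ol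
Product: 16 (4R,7E)-4-(TBSO)-11-[(TBSO)methyl]-3,3,7-trimethyldodeca-7,11-dienoic acid
Conditions: TEMPO (cat.), PhI(OAc)2 (2.5 equiv), MeCN–H2O, rt
Reagents that add atoms: water, O
Why: Oxoammonium (TEMPO/PhI(OAc)2) oxidation takes the primary alcohol through the aldehyde hydrate to the acid and is known to leave isolated alkenes and silyl ethers alone.

Step 9
Reactants: 16 (4R,7E)-4-(TBSO)-11-[(TBSO)methyl]-3,3,7-trimethyldodeca-7,11-dienoic acid
Product: 17 (4R,7E)-4-(TBSO)-11-(hydroxymethyl)-3,3,7-trimethyldodeca-7,11-dienoic acid (seco acid)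
Conditions: HF·pyridine, pyridine, THF, 0 °C
Reagents that add atoms: none
Why: Selective desilylation: buffered HF removes the unhindered primary allylic TBS group much faster than the secondary TBS ether flanked by the quaternary carbon.

Step 10
Reactants: 17 seco acid
Product: 19 (5R,8E)-5-(TBSO)-4,4,8-trimethyl-12-methylidene-1-oxacyclotridec-8-en-2-one, via mixed 2-methyl-6-nitrobenzoic anhydride 18 (not isolated)
Conditions: MNBA, DMAP, CH2Cl2 (high dilution), slow addition of 17, rt
Reagents that add atoms: MNBA, Cc1cccc([N+](=O)[O-])c1C(=O)OC(=O)c1c(C)cccc1[N+](=O)[O-] (aroyl group only in 18)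
Why: Shiina macrolactonisation of a primary allylic alcohol onto the activated acid should close the 13-membered ring readily, helped by the gem-dimethyl group and the E-alkene as conformational restraints.

Step 11
Reactants: 19 (5R,8E)-5-(TBSO)-4,4,8-trimethyl-12-methylidene-1-oxacyclotridec-8-en-2-one
Product: 22 (3R,6E)-3-(TBSO)-2,2,6-trimethyl-10-methylidenecycloundec-6-ene-1-carboxylic acid (either or both epimers at the carboxyl-bearing carbon), via trimethylsilyl ketene acetal 20 (not isolated), via trimethylsilyl ester 21 (not isolated)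
Conditions: TMSCl–Et3N, LDA, THF, −78 °C (internal quench); −78 °C to rt, then 65 °C; 1 M HCl work-up
Reagents that add atoms: TMSCl, C[Si](C)(C)Cl (silicon only in 20 and 21)
Why: Proposed new method: LDA with TMSCl present traps the only enolisable position of 19 (the CH2 between C=O and the quaternary carbon) as silyl ketene acetal 20, and on warming a concerted suprafacial [3,3] shift joins that carbon to the exocyclic =CH2 of the O–CH2–C(=CH2) unit while the ring O–CH2 bond breaks. Because this allyl unit lies in the ring only through its OCH2 and its central carbon, C=O, O and OCH2 leave the ring and the former =CH2 enters it (13 − 3 + 1 = 11), the old OCH2 becoming the exocyclic methylene on C5 and the carbonyl carbon the CO2SiMe3 group on C3 of 21, which aqueous acid hydrolyses to 22. The closest known reaction type is the Ireland–Claisen ring contraction of macrolactones with an endocyclic allyl alkene, which removes four ring atoms; the two-atom version through an exocyclic methylene is not documented, but open-chain methallyl esters of hindered acids rearrange readily and the strongly exothermic change from ketene acetal to silyl ester should pay for the added strain of the eleven-membered ring. The carbocycle is closed transannularly through a six-centre chair or boat array that is bridged between its position 1 (ketene-acetal carbon) and position 5 (central allyl carbon) by the eight-atom chain C2–C1–C11–C10–C9–C8–C7–C6, which is long enough for either array. The only new stereocentre, C3, is governed by ketene-acetal geometry and the chair/boat choice under the bias of the neighbouring C1 silyloxy centre, and it needs no control because both epimers converge on the same diene in step 12, while C1 and the E-C8=C9 alkene lie outside the pericyclic array and are untouched. The selectivity needed is constitutional only, and the substrate secures it: one acidic site, one allyl terminus, no β-leaving group (C2 is quaternary), and in-situ silylation to outrun ketene extrusion or self-condensation.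

Step 12
Reactants: 22 (3R,6E)-3-(TBSO)-2,2,6-trimethyl-10-methylidenecycloundec-6-ene-1-carboxylic acid
Product: 23 tert-butyl{[(1R,3E,8E)-2,2,9-trimethyl-5-methylidenecycloundeca-3,8-dien-1-yl]oxy}dimethylsilane
Conditions: Pb(OAc)4, Cu(OAc)2 (cat.), pyridine, benzene, 80 °C
Reagents that add atoms: none
Why: Kochi-type oxidative decarboxylation: the Pb(IV) carboxylate fragments to CO2 and the secondary C3 radical, Cu(II) oxidises it with loss of a β-hydrogen, and since C2 is quaternary only an allylic C4–H can leave, giving the conjugated C3=C4 alkene, expected E because a Z alkene would press CMe2 against C5 within the ring.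

Step 13
Reactants: 23 TBS ether of the dienol
Product: 24 (1R,3E,8E)-2,2,9-trimethyl-5-methylidenecycloundeca-3,8-dien-1-ol
Conditions: TBAF, THF, 50 °C; H2O
Reagents that add atoms: none
Why: Fluoride desilylation cleaves the Si–O bond only, so the C1–O bond and its configuration are retained.

Step 14
Reactants: 25 vanillic acid (4-hydroxy-3-methoxybenzoic acid)
Product: 27 4-(TBSO)-3-methoxybenzoic acid, via silyl ester silyl ether 26 (not isolated)
Conditions: TBSCl (2.5 equiv), imidazole, DMF, rt; then AcOH–THF–H2O, rt
Reagents that add atoms: TBSCl, CC(C)(C)[Si](C)(C)Cl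
Why: Exhaustive silylation followed by mild acidic hydrolysis exploits the much greater lability of the silyl ester compared with the aryl silyl ether (selective silyl ester cleavage).

Step 15
Reactants: 24 (1R,3E,8E)-2,2,9-trimethyl-5-methylidenecycloundeca-3,8-dien-1-ol; 27 4-(TBSO)-3-methoxybenzoic acid
Product: 29 (1R,3E,8E)-2,2,9-trimethyl-5-methylidenecycloundeca-3,8-dien-1-yl 4-(TBSO)-3-methoxybenzoate, via mixed 2,4,6-trichlorobenzoic anhydride 28 (not isolated)
Conditions: 27, 2,4,6-trichlorobenzoyl chloride, Et3N, toluene, rt; then 24, DMAP, 60 °C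
Reagents that add atoms: 2,4,6-trichlorobenzoyl chloride, O=C(Cl)c1c(Cl)cc(Cl)cc1Cl (aroyl group only in 28)
Why: Yamaguchi esterification delivers a DMAP-activated aroyl group strong enough for the hindered neopentyl-type secondary alcohol, and as an O-acylation it leaves the C1 configuration untouched.

Step 16
Reactants: 29 silyl-protected ester
Product: 30 (1R,3E,8E)-2,2,9-trimethyl-5-methylidenecycloundeca-3,8-dien-1-yl 4-hydroxy-3-methoxybenzoate (target)
Conditions: TBAF, AcOH, THF, 0 °C
Reagents that add atoms: none
Why: Buffered fluoride cleaves the very labile aryl silyl ether (fluoride desilylation) under conditions too mild to affect the hindered benzoate or the diene.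

Compound list
1 | 2-methylprop-2-en-1-ol | C=C(C)CO | starting material
2 | geranyl bromide | CC(C)=CCC/C(C)=C/CBr | starting material
3 | dilithiated methallyl alcohol | [Li]CC(=C)CO[Li] | intermediate
4 | (5E)-6,10-dimethyl-2-methylideneundeca-5,9-dien-1-ol | CC(C)=CCC/C(C)=C/CCC(=C)CO | intermediate
5 | TBS ether of 4 | CC(C)=CCC/C(C)=C/CCC(=C)CO[Si](C)(C)C(C)(C)C | intermediate
6 | (5E)-9-bromo-1-(TBSO)-6,10-dimethyl-2-methylideneundec-5-en-10-ol, racemic | CC(C)(O)C(Br)CC/C(C)=C/CCC(=C)CO[Si](C)(C)C(C)(C)C | intermediate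
7 | tert-butyl{[(5E)-8-(3,3-dimethyloxiran-2-yl)-6-methyl-2-methylideneoct-5-en-1-yl]oxy}dimethylsilane, racemic | CC1(C)OC1CC/C(C)=C/CCC(=C)CO[Si](C)(C)C(C)(C)C | intermediate
8 | (4E)-8-[(TBSO)methyl]-4-methylnona-4,8-dienal | O=CCC/C(C)=C/CCC(=C)CO[Si](C)(C)C(C)(C)C | intermediate
9 | 3-methylbuta-1,2-diene | CC(C)=C=C | starting material
10 | B-(3-methylbut-2-enyl)diisopinocampheylborane | CC(C)=CCB([C@@H]1C[C@@H]2C[C@H]([C@H]1C)C2(C)C)[C@@H]1C[C@@H]2C[C@H]([C@H]1C)C2(C)C | intermediate
11 | diisopinocampheylborinate of 12 | C=CC(C)(C)[C@H](OB([C@@H]1C[C@@H]2C[C@H]([C@H]1C)C2(C)C)[C@@H]1C[C@@H]2C[C@H]([C@H]1C)C2(C)C)CC/C(C)=C/CCC(=C)CO[Si](C)(C)C(C)(C)C | intermediate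
12 | (4R,7E)-11-[(TBSO)methyl]-3,3,7-trimethyldodeca-1,7,11-trien-4-ol | C=CC(C)(C)[C@H](O)CC/C(C)=C/CCC(=C)CO[Si](C)(C)C(C)(C)C | intermediate
13 | bis-TBS ether of 12 | C=CC(C)(C)[C@H](O[Si](C)(C)C(C)(C)C)CC/C(C)=C/CCC(=C)CO[Si](C)(C)C(C)(C)C | intermediate
14 | B-alkylcatecholborane from 13 | c1ccc2OB(CCC(C)(C)[C@H](O[Si](C)(C)C(C)(C)C)CC/C(C)=C/CCC(=C)CO[Si](C)(C)C(C)(C)C)Oc2c1 | intermediate
15 | (4R,7E)-4-(TBSO)-11-[(TBSO)methyl]-3,3,7-trimethyldodeca-7,11-dien-1-ol | OCCC(C)(C)[C@H](O[Si](C)(C)C(C)(C)C)CC/C(C)=C/CCC(=C)CO[Si](C)(C)C(C)(C)C | intermediate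
16 | (4R,7E)-4-(TBSO)-11-[(TBSO)methyl]-3,3,7-trimethyldodeca-7,11-dienoic acid | OC(=O)CC(C)(C)[C@H](O[Si](C)(C)C(C)(C)C)CC/C(C)=C/CCC(=C)CO[Si](C)(C)C(C)(C)C | intermediate
17 | (4R,7E)-4-(TBSO)-11-(hydroxymethyl)-3,3,7-trimethyldodeca-7,11-dienoic acid | OC(=O)CC(C)(C)[C@H](O[Si](C)(C)C(C)(C)C)CC/C(C)=C/CCC(=C)CO | intermediate
18 | mixed anhydride of 17 and 2-methyl-6-nitrobenzoic acid | Cc1cccc([N+](=O)[O-])c1C(=O)OC(=O)CC(C)(C)[C@H](O[Si](C)(C)C(C)(C)C)CC/C(C)=C/CCC(=C)CO | intermediate
19 | (5R,8E)-5-(TBSO)-4,4,8-trimethyl-12-methylidene-1-oxacyclotridec-8-en-2-one | O=C1CC(C)(C)[C@H](O[Si](C)(C)C(C)(C)C)CC/C(C)=C/CCC(=C)CO1 | intermediate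
20 | trimethylsilyl ketene acetal of 19 (C=C geometry open) | C[Si](C)(C)OC1=CC(C)(C)[C@H](O[Si](C)(C)C(C)(C)C)CC/C(C)=C/CCC(=C)CO1 | intermediate
21 | trimethylsilyl ester of 22 | C=C1CC(C(=O)O[Si](C)(C)C)C(C)(C)[C@H](O[Si](C)(C)C(C)(C)C)CC/C(C)=C/CC1 | intermediate
22 | (3R,6E)-3-(TBSO)-2,2,6-trimethyl-10-methylidenecycloundec-6-ene-1-carboxylic acid (C1 of this name not defined) | C=C1CC(C(=O)O)C(C)(C)[C@H](O[Si](C)(C)C(C)(C)C)CC/C(C)=C/CC1 | intermediate
23 | tert-butyl{[(1R,3E,8E)-2,2,9-trimethyl-5-methylidenecycloundeca-3,8-dien-1-yl]oxy}dimethylsilane | C=C1/C=C/C(C)(C)[C@H](O[Si](C)(C)C(C)(C)C)CC/C(C)=C/CC1 | intermediate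
24 | (1R,3E,8E)-2,2,9-trimethyl-5-methylidenecycloundeca-3,8-dien-1-ol | C=C1/C=C/C(C)(C)[C@H](O)CC/C(C)=C/CC1 | intermediate
25 | vanillic acid | COc1cc(C(=O)O)ccc1O | starting material
26 | TBS 4-(TBSO)-3-methoxybenzoate | COc1cc(C(=O)O[Si](C)(C)C(C)(C)C)ccc1O[Si](C)(C)C(C)(C)C | intermediate
27 | 4-(TBSO)-3-methoxybenzoic acid | COc1cc(C(=O)O)ccc1O[Si](C)(C)C(C)(C)C | intermediate
28 | mixed anhydride of 27 and 2,4,6-trichlorobenzoic acid | COc1cc(C(=O)OC(=O)c2c(Cl)cc(Cl)cc2Cl)ccc1O[Si](C)(C)C(C)(C)C | intermediate
29 | (1R,3E,8E)-2,2,9-trimethyl-5-methylidenecycloundeca-3,8-dien-1-yl 4-(TBSO)-3-methoxybenzoate | C=C1/C=C/C(C)(C)[C@H](OC(=O)c2ccc(O[Si](C)(C)C(C)(C)C)c(OC)c2)CC/C(C)=C/CC1 | intermediate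
30 | (1R,3E,8E)-2,2,9-trimethyl-5-methylidenecycloundeca-3,8-dien-1-yl 4-hydroxy-3-methoxybenzoate | C=C1/C=C/C(C)(C)[C@H](OC(=O)c2ccc(O)c(OC)c2)CC/C(C)=C/CC1 | target

Total step count: 16. Longest linear sequence: 15 (steps 1–13, 15, 16).

Steps most likely to fail

Step 11. The ketene acetal may not reach the bridged six-centre geometry before it is lost by desilylation, C-silylation or ketene extrusion, so that the lactone is returned or degraded instead of contracted. The fallback sets out from 17 and comes back at 22, and it closes the C3–C4 bond by known enolate alkylation instead of by rearrangement. Compound 17 is esterified with TMSCHN2 to the hydroxy methyl ester F1. An Appel reaction (CBr4, PPh3, CH2Cl2) then gives the allylic bromide F2. Slow addition of F2 to KHMDS in THF at high dilution should give, by intramolecular SN2 alkylation of the ester enolate, the cycloundecene methyl ester F3; both CH2 termini of the 2-methyleneallyl unit lead to the same constitution. Nucleophilic demethylation (LiI, pyridine, reflux) avoids attack at the hindered carbonyl and delivers 22.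

Step 12. The C3 radical may add transannularly to the C8=C9 or C5 alkene, or undergo ligand transfer instead of β-hydrogen loss, and Pb(IV) may attack the alkenes. The fallback sets out from 22 and comes back at 23. It replaces oxidative elimination by fast group transfer followed by a polar syn-elimination. Compound 22 is coupled with N-hydroxypyridine-2-thione (DCC, CH2Cl2, dark) to the Barton ester F4. Visible-light photolysis in the presence of PhSeSePh (Barton decarboxylative selenation) gives the C3 phenyl selenide F5. Oxidation with one equivalent of mCPBA at −78 °C gives the selenoxide F6, which on warming with i-Pr2NH eliminates toward C4, the only carbon bearing a β-hydrogen, to give 23.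

Step 7. Site selectivity may be lost, because the vinyl group is slowed by the adjacent quaternary carbon and the 1,1-disubstituted alkene may then compete for the borane. The fallback sets out from 13 and comes back at 16, and it replaces hydroboration by palladium oxidation chemistry that responds only to monosubstituted alkenes. A nitrite-modified, aldehyde-selective Wacker oxidation [PdCl2(PhCN)2, CuCl2, AgNO2, t-BuOH–MeNO2, O2], a method established for vinyl groups on quaternary carbons, should give the aldehyde F7. Pinnick oxidation (NaClO2, NaH2PO4, 2-methylbut-2-ene, t-BuOH–H2O) then gives 16.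

Further compounds
F1 | step 11 | methyl (4R,7E)-4-(TBSO)-11-(hydroxymethyl)-3,3,7-trimethyldodeca-7,11-dienoate | COC(=O)CC(C)(C)[C@H](O[Si](C)(C)C(C)(C)C)CC/C(C)=C/CCC(=C)CO
F2 | step 11 | methyl (4R,7E)-11-(bromomethyl)-4-(TBSO)-3,3,7-trimethyldodeca-7,11-dienoate | COC(=O)CC(C)(C)[C@H](O[Si](C)(C)C(C)(C)C)CC/C(C)=C/CCC(=C)CBr
F3 | step 11 | methyl (3R,6E)-3-(TBSO)-2,2,6-trimethyl-10-methylidenecycloundec-6-ene-1-carboxylate | C=C1CC(C(=O)OC)C(C)(C)[C@H](O[Si](C)(C)C(C)(C)C)CC/C(C)=C/CC1
F4 | step 12 | 2-thioxopyridin-1(2H)-yl ester of 22 (Barton ester) | C=C1CC(C(=O)ON2C=CC=CC2=S)C(C)(C)[C@H](O[Si](C)(C)C(C)(C)C)CC/C(C)=C/CC1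
F5 | step 12 | C3 phenyl selenide of the cycloundecene silyl ether | C=C1CC([Se]c2ccccc2)C(C)(C)[C@H](O[Si](C)(C)C(C)(C)C)CC/C(C)=C/CC1
F6 | step 12 | selenoxide of F5 | C=C1CC([Se](=O)c2ccccc2)C(C)(C)[C@H](O[Si](C)(C)C(C)(C)C)CC/C(C)=C/CC1
F7 | step 7 | (4R,7E)-4-(TBSO)-11-[(TBSO)methyl]-3,3,7-trimethyldodeca-7,11-dienal | O=CCC(C)(C)[C@H](O[Si](C)(C)C(C)(C)C)CC/C(C)=C/CCC(=C)CO[Si](C)(C)C(C)(C)C
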